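The route rests on cutting the bond between C-1 of the free-phenol ring (ring A) and its quaternary carbinol carbon C-7. The key step exploits that C-7 is a tertiary benzylic alcohol whose C–O bond can stand in for a C–B bond, and that ring B carries the identical (S)-carbinol at C-1′/C-7′. The α-lithiated (S)-6-methylheptan-2-yl triisopropylbenzoate therefore captures both boron atoms of an ether-linked bis(aryl neopentyl glycol boronate) made from one monomer. Stereospecific 1,2-aryl shifts forge C-1–C-7, and likewise C-1′–C-7′, with both quaternary stereocentres in one operation, and oxidation reveals the carbinols.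

Key step: step 10

Remark: ring A is the sydonol unit with the free phenol, ring B the O-benzylated unit, and primed numbers refer to ring B. (R)-Propylene oxide, isopentylmagnesium bromide solution and methyl 4-bromo-3-hydroxybenzoate are taken as commercial.

Step 1
Reactants: 1 (R)-2-methyloxirane; 2 isopentylmagnesium bromide
Product: 3 (R)-6-methylheptan-2-ol
Conditions: CuI (10 mol %), THF, −30 → 0 °C; aq. NH4Cl
Reagents that add atoms: none
Why: Copper-catalysed SN2 opening of the epoxide by the Grignard reagent at the unsubstituted CH2 leaves the C–O stereocentre untouched, so the (R)-epoxide should give the (R)-alcohol.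

Step 2
Reactants: 3 (R)-6-methylheptan-2-ol
Product: 4 (S)-6-methylheptan-2-yl 2,4,6-triisopropylbenzoate
Conditions: 2,4,6-triisopropylbenzoic acid, PPh3, DIAD, THF, 0 °C → rt
Reagents that add atoms: 2,4,6-triisopropylbenzoic acid CC(C)c1cc(C(C)C)c(C(=O)O)c(C(C)C)c1
Why: Mitsunobu esterification displaces the oxyphosphonium group by the hindered carboxylate in an SN2 step with inversion, so the (R)-alcohol should give the (S)-benzoate needed for directed α-lithiation.

Step 3
Reactants: 5 methyl 4-bromo-3-hydroxybenzoate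
Product: 6 methyl 3-(allyloxy)-4-bromobenzoate
Conditions: allyl bromide, K2CO3, DMF, rt
Reagents that add atoms: allyl bromide C=CCBr
Why: Williamson O-alkylation of the phenoxide installs a small allyl group that is inert to the low-temperature organolithium steps and removable later under neutral Pd(0) conditions.

Step 4
Reactants: 6 methyl 3-(allyloxy)-4-bromobenzoate
Product: 7 [3-(allyloxy)-4-bromophenyl]methanol
Conditions: DIBAL-H, CH2Cl2, −78 → 0 °C; Rochelle salt
Reagents that add atoms: none
Why: Hydride reduction of the aryl ester with DIBAL-H should give the benzylic alcohol without touching the aryl bromide or the allyl ether.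

Step 5
Reactants: 7 [3-(allyloxy)-4-bromophenyl]methanol
Product: 8 {[3-(allyloxy)-4-bromobenzyl]oxy}(tert-butyl)dimethylsilane
Conditions: TBSCl, imidazole, CH2Cl2, rt
Reagents that add atoms: tert-butyldimethylsilyl chloride CC(C)(C)[Si](C)(C)Cl
Why: Imidazole-assisted silylation of the primary alcohol removes the only acidic proton before the organolithium steps.

Step 6
Reactants: 8 {[3-(allyloxy)-4-bromobenzyl]oxy}(tert-butyl)dimethylsilane
Product: 11 2-[2-(allyloxy)-4-({[tert-butyl(dimethyl)silyl]oxy}methyl)phenyl]-5,5-dimethyl-1,3,2-dioxaborinane, via aryllithium 9 (not isolated), via lithium triisopropoxyborate 10 (not isolated)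
Conditions: n-BuLi, THF, −78 °C; B(OiPr)3, −78 °C → rt; neopentyl glycol, AcOH, rt
Reagents that add atoms: triisopropyl borate CC(C)OB(OC(C)C)OC(C)C; neopentyl glycol OCC(C)(C)CO
Why: Bromine–lithium exchange at −78 °C is faster than any reaction at the allyl ether, and electrophilic borylation of the aryllithium followed by transesterification with the diol should give the neopentyl glycol boronate that serves as precursor of both rings.

Step 7
Reactants: 11 2-[2-(allyloxy)-4-({[tert-butyl(dimethyl)silyl]oxy}methyl)phenyl]-5,5-dimethyl-1,3,2-dioxaborinane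
Product: 12 2-[2-(allyloxy)-4-(bromomethyl)phenyl]-5,5-dimethyl-1,3,2-dioxaborinane
Conditions: Ph3PBr2, CH2Cl2, 0 °C → rt
Reagents that add atoms: triphenylphosphine dibromide BrP(Br)(c1ccccc1)(c1ccccc1)c1ccccc1
Why: Ph3PBr2 converts a primary benzylic TBS ether directly into the bromide through an alkoxyphosphonium bromide (Appel-type SN2) under neutral conditions that an aryl boronic ester should tolerate.

Step 8
Reactants: 11 2-[2-(allyloxy)-4-({[tert-butyl(dimethyl)silyl]oxy}methyl)phenyl]-5,5-dimethyl-1,3,2-dioxaborinane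
Product: 13 5-({[tert-butyl(dimethyl)silyl]oxy}methyl)-2-(5,5-dimethyl-1,3,2-dioxaborinan-2-yl)phenol
Conditions: Pd(PPh3)4 (5 mol %), morpholine, THF, rt
Reagents that add atoms: none
Why: In this Tsuji–Trost-type deallylation Pd(0) ionises the aryl allyl ether and morpholine traps the π-allyl complex, which should free the phenol under neutral conditions without added inorganic base, in which the aryl boronate does not transmetalate.

Step 9
Reactants: 12 2-[2-(allyloxy)-4-(bromomethyl)phenyl]-5,5-dimethyl-1,3,2-dioxaborinane; 13 5-({[tert-butyl(dimethyl)silyl]oxy}methyl)-2-(5,5-dimethyl-1,3,2-dioxaborinan-2-yl)phenol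
Product: 14 2-[2-(allyloxy)-4-({5-({[tert-butyl(dimethyl)silyl]oxy}methyl)-2-(5,5-dimethyl-1,3,2-dioxaborinan-2-yl)phenoxy}methyl)phenyl]-5,5-dimethyl-1,3,2-dioxaborinane
Conditions: Cs2CO3, DMF, rt
Reagents that add atoms: none
Why: In this Williamson ether synthesis the caesium phenoxide of 13 displaces the benzylic bromide of 12 (SN2), while the silyl ether and both neopentyl glycol boronates should be inert under anhydrous carbonate conditions.

Step 10
Reactants: 4 (S)-6-methylheptan-2-yl 2,4,6-triisopropylbenzoate; 14 2-[2-(allyloxy)-4-({5-({[tert-butyl(dimethyl)silyl]oxy}methyl)-2-(5,5-dimethyl-1,3,2-dioxaborinan-2-yl)phenoxy}methyl)phenyl]-5,5-dimethyl-1,3,2-dioxaborinane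
Product: 18 (2S)-2-[2-(allyloxy)-4-({5-({[tert-butyl(dimethyl)silyl]oxy}methyl)-2-[(2S)-2-hydroxy-6-methylheptan-2-yl]phenoxy}methyl)phenyl]-6-methylheptan-2-ol, via lithiated benzoate 15 (not isolated), via dilithium bis(boronate) complex 16 (not isolated), via bis(tertiary boronic ester) 17 (not isolated)
Conditions: 4 (3.0 equiv), s-BuLi (2.8 equiv), TMEDA, CPME, −60 °C; 14 (1.0 equiv), −60 °C → rt, then 40 °C; then NaOH, H2O2, THF/H2O, 0 °C → rt
Reagents that add atoms: hydrogen peroxide OO
Why: s-BuLi/TMEDA removes the carbinol proton of 4 with retention (carbonyl-directed, 15 being configurationally stable at −60 °C), two molecules of 15 attack the two boron atoms of 14 with retention to give the bis(boronate) complex 16, and on warming each aryl carbon (C-1 of ring A, C-1′ of ring B) migrates from boron to the neighbouring carbon anti-periplanar to the departing triisopropylbenzoate, forming C-1–C-7 and C-1′–C-7′ with inversion, after which oxidation of both C–B bonds of 17 with retention reveals the two tertiary alcohols. The closest known reaction type is the lithiation–borylation of secondary dialkyl 2,4,6-triisopropylbenzoates with aryl neopentyl glycol boronic esters, a stereospecific 1,2-metallate rearrangement of the Matteson type, here run at both boron centres of one substrate. No ring is closed. Both new stereocentres (C-7 and C-7′) should be set as (S) solely by the (S) configuration of 4 through the retention–retention–inversion–retention sequence, each independently of the other, so that any minor enantiomer of 4 should end up mainly in a separable diastereomer. The step needs capture of 15 at both boron atoms in preference to deprotonation of the ArCH2OAr methylene, complete twofold conversion, and aryl migration in preference to oxygen migration; the excess of 15, the electrophilic and little-hindered neopentyl glycol boronates with only primary alkoxy groups ortho to boron, the absence of any free OH and the high migratory aptitude of electron-rich aryl groups should secure this.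

Step 11
Reactants: 18 (2S)-2-[2-(allyloxy)-4-({5-({[tert-butyl(dimethyl)silyl]oxy}methyl)-2-[(2S)-2-hydroxy-6-methylheptan-2-yl]phenoxy}methyl)phenyl]-6-methylheptan-2-ol
Product: 20 disydonol A, via phenol 19 (not isolated)
Conditions: Pd(PPh3)4 (5 mol %), morpholine, THF, rt; then TBAF, THF, rt
Reagents that add atoms: none
Why: Pd(0)-catalysed allyl transfer to morpholine (Tsuji–Trost deallylation) should free the ring-A phenol and fluoride then cleaves the primary TBS ether, neither operation touching the two tertiary stereocentres.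

Compound list
1 | (R)-2-methyloxirane ((R)-propylene oxide) | C[C@@H]1CO1 | starting material
2 | isopentylmagnesium bromide ((3-methylbutyl)magnesium bromide) | CC(C)CC[Mg]Br | starting material
3 | (R)-6-methylheptan-2-ol | CC(C)CCC[C@@H](C)O | intermediate
4 | (S)-6-methylheptan-2-yl 2,4,6-triisopropylbenzoate | CC(C)CCC[C@H](C)OC(=O)c1c(C(C)C)cc(C(C)C)cc1C(C)C | intermediate
5 | methyl 4-bromo-3-hydroxybenzoate | COC(=O)c1ccc(Br)c(O)c1 | starting material
6 | methyl 3-(allyloxy)-4-bromobenzoate | COC(=O)c1ccc(Br)c(OCC=C)c1 | intermediate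
7 | [3-(allyloxy)-4-bromophenyl]methanol | OCc1ccc(Br)c(OCC=C)c1 | intermediate
8 | {[3-(allyloxy)-4-bromobenzyl]oxy}(tert-butyl)dimethylsilane | CC(C)(C)[Si](C)(C)OCc1ccc(Br)c(OCC=C)c1 | intermediate
9 | [2-(allyloxy)-4-({[tert-butyl(dimethyl)silyl]oxy}methyl)phenyl]lithium (aryllithium from 8) | [Li]c1ccc(CO[Si](C)(C)C(C)(C)C)cc1OCC=C | intermediate
10 | lithium [2-(allyloxy)-4-({[tert-butyl(dimethyl)silyl]oxy}methyl)phenyl]tri(isopropoxy)borate | [Li+].CC(C)O[B-](OC(C)C)(OC(C)C)c1ccc(CO[Si](C)(C)C(C)(C)C)cc1OCC=C | intermediate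
11 | 2-[2-(allyloxy)-4-({[tert-butyl(dimethyl)silyl]oxy}methyl)phenyl]-5,5-dimethyl-1,3,2-dioxaborinane | C=CCOc1cc(CO[Si](C)(C)C(C)(C)C)ccc1B1OCC(C)(C)CO1 | intermediate
12 | 2-[2-(allyloxy)-4-(bromomethyl)phenyl]-5,5-dimethyl-1,3,2-dioxaborinane | C=CCOc1cc(CBr)ccc1B1OCC(C)(C)CO1 | intermediate
13 | 5-({[tert-butyl(dimethyl)silyl]oxy}methyl)-2-(5,5-dimethyl-1,3,2-dioxaborinan-2-yl)phenol | Oc1cc(CO[Si](C)(C)C(C)(C)C)ccc1B1OCC(C)(C)CO1 | intermediate
14 | 2-[2-(allyloxy)-4-({5-({[tert-butyl(dimethyl)silyl]oxy}methyl)-2-(5,5-dimethyl-1,3,2-dioxaborinan-2-yl)phenoxy}methyl)phenyl]-5,5-dimethyl-1,3,2-dioxaborinane | C=CCOc1cc(COc2cc(CO[Si](C)(C)C(C)(C)C)ccc2B3OCC(C)(C)CO3)ccc1B4OCC(C)(C)CO4 | intermediate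
15 | (S)-2-lithio-6-methylheptan-2-yl 2,4,6-triisopropylbenzoate (Li in the place of the carbinol H of 4) | CC(C)CCC[C@]([Li])(C)OC(=O)c1c(C(C)C)cc(C(C)C)cc1C(C)C | intermediate
16 | dilithium bis(boronate) complex of two molecules of 15 with 14 (each boron in the place of Li; retention at both carbons) | [Li+].[Li+].CC(C)CCC[C@](C)(OC(=O)c1c(C(C)C)cc(C(C)C)cc1C(C)C)[B-]2(OCC(C)(C)CO2)c3ccc(COc4cc(CO[Si](C)(C)C(C)(C)C)ccc4[B-]5(OCC(C)(C)CO5)[C@@](C)(OC(=O)c6c(C(C)C)cc(C(C)C)cc6C(C)C)CCCC(C)C)cc3OCC=C | intermediate
17 | bis(tertiary neopentyl glycol boronic ester) of the protected dimer (a 5,5-dimethyl-1,3,2-dioxaborinan-2-yl group on C-7 and on C-7′ in the place of the later OH groups; both carbons R by the CIP rules because boron ranks lowest) | CC(C)CCC[C@](C)(B1OCC(C)(C)CO1)c2ccc(COc3cc(CO[Si](C)(C)C(C)(C)C)ccc3[C@@](C)(B4OCC(C)(C)CO4)CCCC(C)C)cc2OCC=C | intermediate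
18 | (2S)-2-[2-(allyloxy)-4-({5-({[tert-butyl(dimethyl)silyl]oxy}methyl)-2-[(2S)-2-hydroxy-6-methylheptan-2-yl]phenoxy}methyl)phenyl]-6-methylheptan-2-ol | CC(C)CCC[C@](C)(O)c1ccc(COc2cc(CO[Si](C)(C)C(C)(C)C)ccc2[C@@](C)(O)CCCC(C)C)cc1OCC=C | intermediate
19 | 2-[(2S)-2-hydroxy-6-methylheptan-2-yl]-5-({5-({[tert-butyl(dimethyl)silyl]oxy}methyl)-2-[(2S)-2-hydroxy-6-methylheptan-2-yl]phenoxy}methyl)phenol | CC(C)CCC[C@](C)(O)c1ccc(COc2cc(CO[Si](C)(C)C(C)(C)C)ccc2[C@@](C)(O)CCCC(C)C)cc1O | intermediate
20 | disydonol A: 2-[(2S)-2-hydroxy-6-methylheptan-2-yl]-5-({5-(hydroxymethyl)-2-[(2S)-2-hydroxy-6-methylheptan-2-yl]phenoxy}methyl)phenol | CC(C)CCC[C@](C)(O)c1ccc(COc2cc(CO)ccc2[C@@](C)(O)CCCC(C)C)cc1O | target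

Total step count: 11. Longest linear sequence: 8 steps (from 5 through steps 3, 4, 5, 6, 7, 9, 10, 11 to 20).

Steps most likely to fail

Step 10 (key step). Only one of the two boron atoms may be homologated, boronate formation next to the ortho-alkoxy groups may be slow or reversible on the large substrate, or the lithiated benzoate may deprotonate the ArCH2OAr methylene. The fallback sets out from 11 and comes back at 18. It makes each aryl–carbinol bond at the monomer stage, where a single lithiation–borylation on a small boronate without an ArCH2OAr methylene is needed, and joins the two halves last through the ether oxygen. Lithiated benzoate 15 (from 4, s-BuLi, TMEDA, CPME, −60 °C) is added to 11 to give the lithium boronate complex F1. On warming this should rearrange by the invertive 1,2-aryl shift to 2-{(2R)-2-[2-(allyloxy)-4-({[tert-butyl(dimethyl)silyl]oxy}methyl)phenyl]-6-methylheptan-2-yl}-5,5-dimethyl-1,3,2-dioxaborinane F2. Oxidation (NaOH, H2O2, THF/H2O) should give (2S)-2-[2-(allyloxy)-4-({[tert-butyl(dimethyl)silyl]oxy}methyl)phenyl]-6-methylheptan-2-ol F3. One portion of F3 is desilylated (TBAF, THF) to (2S)-2-[2-(allyloxy)-4-(hydroxymethyl)phenyl]-6-methylheptan-2-ol F4. Appel bromination selective for the primary benzylic alcohol (CBr4, PPh3, CH2Cl2, 0 °C) should then give (2S)-2-[2-(allyloxy)-4-(bromomethyl)phenyl]-6-methylheptan-2-ol F5. The other portion of F3 is deallylated (Pd(PPh3)4, morpholine, THF, rt) to 5-({[tert-butyl(dimethyl)silyl]oxy}methyl)-2-[(2S)-2-hydroxy-6-methylheptan-2-yl]phenol F6. Williamson alkylation of F6 with F5 (Cs2CO3, DMF, rt), in which only the phenol is acidic enough to react, should then give 18.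

Step 8. The π-allyl palladium intermediate may couple with the aryl boronate instead of being trapped by the amine, or the boronate may be lost by protodeboronation once the ortho phenol is free. The fallback sets out from 8 and comes back at 13. It removes the allyl group before boron is present and introduces boron by palladium catalysis instead of through an organolithium. Deallylation of 8 (Pd(PPh3)4, morpholine, THF, rt) should give 2-bromo-5-({[tert-butyl(dimethyl)silyl]oxy}methyl)phenol F7. Miyaura borylation of F7 (bis(neopentyl glycolato)diboron, PdCl2(dppf), KOAc, dioxane, 80 °C), which tolerates the free phenol, should then give 13.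

Step 7. The phosphonium bromide reagent may attack the allyl aryl ether or its alkene, or the boronate may be lost by hydrolysis during the exchange of silyl ether for bromide. The fallback sets out from 11 and comes back at 14, avoiding bromide 12 altogether. Buffered desilylation of 11 (TBAF, AcOH, THF) should give [3-(allyloxy)-4-(5,5-dimethyl-1,3,2-dioxaborinan-2-yl)phenyl]methanol F8. Mitsunobu etherification of F8 with phenol 13 (PPh3, DIAD, toluene, 0 °C → rt) should then give 14 under neutral conditions.

Further compounds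
F1 | step 10 | lithium boronate complex of 15 with 11 (boron in the place of Li; retention) | [Li+].CC(C)CCC[C@](C)(OC(=O)c1c(C(C)C)cc(C(C)C)cc1C(C)C)[B-]1(OCC(C)(C)CO1)c1ccc(CO[Si](C)(C)C(C)(C)C)cc1OCC=C
F2 | step 10 | 2-{(2R)-2-[2-(allyloxy)-4-({[tert-butyl(dimethyl)silyl]oxy}methyl)phenyl]-6-methylheptan-2-yl}-5,5-dimethyl-1,3,2-dioxaborinane | CC(C)CCC[C@](C)(B1OCC(C)(C)CO1)c1ccc(CO[Si](C)(C)C(C)(C)C)cc1OCC=C
F3 | step 10 | (2S)-2-[2-(allyloxy)-4-({[tert-butyl(dimethyl)silyl]oxy}methyl)phenyl]-6-methylheptan-2-ol | CC(C)CCC[C@](C)(O)c1ccc(CO[Si](C)(C)C(C)(C)C)cc1OCC=C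
F4 | step 10 | (2S)-2-[2-(allyloxy)-4-(hydroxymethyl)phenyl]-6-methylheptan-2-ol | CC(C)CCC[C@](C)(O)c1ccc(CO)cc1OCC=C
F5 | step 10 | (2S)-2-[2-(allyloxy)-4-(bromomethyl)phenyl]-6-methylheptan-2-ol | CC(C)CCC[C@](C)(O)c1ccc(CBr)cc1OCC=C
F6 | step 10 | 5-({[tert-butyl(dimethyl)silyl]oxy}methyl)-2-[(2S)-2-hydroxy-6-methylheptan-2-yl]phenol | CC(C)CCC[C@](C)(O)c1ccc(CO[Si](C)(C)C(C)(C)C)cc1O
F7 | step 8 | 2-bromo-5-({[tert-butyl(dimethyl)silyl]oxy}methyl)phenol | Oc1cc(CO[Si](C)(C)C(C)(C)C)ccc1Br
F8 | step 7 | [3-(allyloxy)-4-(5,5-dimethyl-1,3,2-dioxaborinan-2-yl)phenyl]methanol | C=CCOc1cc(CO)ccc1B1OCC(C)(C)CO1
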